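The numbers were drawn at random within sensible limits.

A slow exchange between target and isomer of the product shows in these flasks as far as some product is still young when the reading is taken.

in all of them: precatalyst 2.0 µM
- violet: substrate 20 mM (fed, over 1.20 min); time 1.5 min; all but substrate at the start; substrate goes in evenly over 1.20 min, the run ends at 1.5 min
- blue: substrate 20 mM; time 1.5 min; a closed flask charged with all of it at once and left for 1.5 min
- amber: substrate 20 mM; a single well-mixed tank run continuously and read at steady state, 1.5 min in it on average

    substrate + enzyme → target + enzyme, rate k1*[substrate]*[enzyme]/(1 + ([substrate]/Km1) + ([substrate]/Ksi1)^2) (Km1 = 18 mM, Ksi1 = 14 mM, k1 = 1.3 × 10⁵ M⁻¹ s⁻¹)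
    precatalyst → enzyme (k2 = 0.12 s⁻¹)
    target ⇌ isomer of the product (K3 = 0.74, k3 = 0.036 s⁻¹)

* the set-up with the highest amount of target at the outlet or at the end, in percent of the substrate put in ("none" if the first two lie within 2 percentage points) (violet / blue / amber / none)
* amount of target at the outlet or at the end, in percent of the substrate put in, violet
* amount of target at the outlet or at the end, in percent of the substrate put in, blue
* amount of target at the outlet or at the end, in percent of the substrate put in, amber

- the stated concentrations are those of everything mixed, before any reaction; amounts are the same in each set-up
- the feed brings no volume worth counting
- run time (violet): 1.5 min

Follow one molecule of substrate. Enzyme turns it into target, and from then on it flips between target and isomer of the product like a first-order system, with final value f = 57.5% and time constant τ = 11.8 s. Call τ the memory time (the usual term is relaxation time), the time in which a molecule's surplus chance of being target over f shrinks by the factor e. At age a, the chance of being target is f plus the rest of the way to certainty times exp(−a/τ). The yield is conversion times this chance, averaged over ages.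

Blue and violet hold the same charges and differ in when their molecules are born. In blue, my reckoning of the integrated rate law, with the brake and the enzyme lag 8.33 s included, takes substrate down to 1.00% by about 34.2 s. Product born at that moment is 55.8 s old at the reading, longer than τ, so my reckoning puts blue roughly 0.38 percentage points above f. In violet, the turnover time 3.85 s is shorter than the dosing time 1.20 min, so births spread evenly over the feed. The mean memory left is then about 0.0495, giving 59.6%. In amber, ages spread exponentially around 1.5 min, so the mean memory is 0.116. With the brake left out, this gives 59.6%. Violet and amber lie closer than 2 points, so my reckoning says none.

The forecast gives 59.8% for violet, 57.6% for blue, 59.5% for amber and best none, holding that “Product formed late is still target-rich”. Its violet stands 0.20 points above mine.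

The simulation gives 59.7% for violet, 57.6% for blue, 59.5% for amber, and best none. In violet, enzyme worked through the feed with substrate at 5.78% of the charge after 0.750 min, while target was already passing to isomer of the product. Violet held 5.72% substrate and 61.2% target at the end of the feed, and 0.0567% substrate and 59.7% target at the end of the run. Violet's reading leaves memory 0.0536, an equivalent age of 34.6 s. The neighbour of violet with a quarter of the precatalyst ends at 55.3% target, below the forecast's violet range, with 12.4% substrate left. Its converted product reads memory 0.134, an equivalent age of 23.8 s.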